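**Retrosynthetic overview**
- Last bond: acylation of the C19 primary alcohol of labda-13(16),14-diene-8α,19-diol with 4-methoxycinnamoyl chloride; the diol comes from LiAlH4 cleavage of a C19 8-phenylmenthyl ester.
- The 8α-OH and the 2-substituted butadiene both come from an ambreinolide-type δ-lactone (C8–O–C13=O): vinyllithium opens it, then Wittig methylenation; the C3 ketone is removed first.
- Key step: the keto lactone comes from an acyclic β-keto ester diene; Mn(OAc)3 turns the normally nucleophilic α-carbon (C4) into an electrophilic α-acyl radical that bonds to C5 of a nucleophilic alkene.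
- Ring order, all in that one flask: ring A (C4–C5), ring B (C10–C9), then lactone ring C (C8–O) after oxidation of the C8 radical to the cation; the auxiliary fixes the absolute configuration.
- The acyclic precursor comes from γ-alkylation of the auxiliary 2-methylacetoacetate dianion with an (E,E)-allylic bromide built from geranyl bromide and tert-butyl acetate.

Assumption: the SMILES is read as (4S,5R,8R,9R,10S), i.e. the normal-labdane 8α-hydroxy-13(16),14-dien-19-yl ester with CH2O on the axial 4β position; labdane numbering is used for the cyclic compounds, R* = (1R,2S,5R)-8-phenylmenthyl, and (−)-8-phenylmenthol and 4-methoxycinnamoyl chloride are taken as purchasable.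

**Step 1**
Reactants: 1 geranyl bromide; 2 tert-butyl acetate
Product: 4 tert-butyl (4E)-5,9-dimethyldeca-4,8-dienoate, via lithium enolate of tert-butyl acetate 3 (not isolated)
Conditions: LiN(iPr)2 (1.1 equiv), THF, −78 °C; then 1, DMPU, −78 → 0 °C
Reagents that add atoms: none
Why: Ester enolate alkylation (SN2 at the primary allylic bromide) keeps the (E)-alkene and installs the two-carbon acid arm that becomes C12–C13.

**Step 2**
Reactants: 4 tert-butyl (4E)-5,9-dimethyldeca-4,8-dienoate
Product: 5 tert-butyl (4E,8E)-10-hydroxy-5,9-dimethyldeca-4,8-dienoate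
Conditions: SeO2 (0.3 equiv), t-BuOOH (3 equiv), salicylic acid (0.1 equiv), CH2Cl2, 0 °C → rt
Reagents that add atoms: selenium dioxide, O=[Se]=O (oxygen carrier); tert-butyl hydroperoxide, CC(C)(C)OO (terminal oxygen source)
Why: SeO2/t-BuOOH allylic oxidation (ene reaction then [2,3]-sigmatropic shift) hydroxylates the (E)-methyl of the terminal prenyl group selectively, giving the (E)-allylic alcohol.

**Step 3**
Reactants: 5 tert-butyl (4E,8E)-10-hydroxy-5,9-dimethyldeca-4,8-dienoate
Product: 6 tert-butyl (4E,8E)-10-bromo-5,9-dimethyldeca-4,8-dienoate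
Conditions: CBr4, PPh3, CH2Cl2, 0 °C
Reagents that add atoms: carbon tetrabromide, BrC(Br)(Br)Br
Why: The Appel reaction converts the primary allylic alcohol into the bromide under neutral conditions that spare the tert-butyl ester and both alkene geometries.

**Step 4**
Reactants: 7 ethyl 2-methyl-3-oxobutanoate; 8 (1R,2S,5R)-8-phenylmenthol
Product: 9 (1R,2S,5R)-8-phenylmenthyl 2-methyl-3-oxobutanoate
Conditions: DMAP (0.3 equiv), toluene, reflux, EtOH removed over 4 Å sieves
Reagents that add atoms: none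
Why: DMAP-catalysed transesterification of the β-keto ester (through the acyl ketene) attaches the chiral auxiliary, and the α-stereocentre is irrelevant because it later becomes the radical centre.

**Step 5**
Reactants: 9 (1R,2S,5R)-8-phenylmenthyl 2-methyl-3-oxobutanoate; 6 tert-butyl (4E,8E)-10-bromo-5,9-dimethyldeca-4,8-dienoate
Product: 11 1-[(1R,2S,5R)-8-phenylmenthyl] 14-tert-butyl (6E,10E)-2,6,10-trimethyl-3-oxotetradeca-6,10-dienedioate, via keto ester dianion 10 (not isolated)
Conditions: NaH, THF, 0 °C; n-BuLi, 0 °C; then 6, 0 °C; aq NH4Cl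
Reagents that add atoms: none
Why: Weiler dianion alkylation, in which the γ-carbanion is the most nucleophilic site and displaces the allylic bromide by SN2 while the tert-butyl ester is untouched.

**Step 6**
Reactants: 11 1-[(1R,2S,5R)-8-phenylmenthyl] 14-tert-butyl (6E,10E)-2,6,10-trimethyl-3-oxotetradeca-6,10-dienedioate
Product: 14 (1R,2S,5R)-8-phenylmenthyl 3,13-dioxo-8α,13-epoxy-14,15,16-trinorlabdan-19-oate, via C4 α-keto ester radical 12 (not isolated), via bicyclic C8 cation 13 (not isolated)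
Conditions: Mn(OAc)3·2H2O (2.5 equiv), Cu(OTf)2 (0.2 equiv), Yb(OTf)3 (1.0 equiv), CF3CH2OH, −5 °C → rt
Reagents that add atoms: none
Why: Proposed new method: Mn(OAc)3 oxidises the Yb(OTf)3-activated β-keto ester enol to an electrophilic α-acyl radical (reversed polarity at C4) that adds 6-endo to C5 of the electron-rich alkene and then C10 to C9 through a chair–chair transition state with the ester axial (sets 4β-CO2R*, 5α-H, 10β-CH3, 9α-H), the phenyl ring of the auxiliary shielding one face of the radical so that the (4S,5R,10S) series forms, after which the tertiary C8 radical is oxidised by Mn(OAc)3/Cu(OTf)2 to the cation and captured by the tert-butyl ester carbonyl from the equatorial α-face away from the axial C10 methyl with loss of isobutene (sets 8α-O); the closest known reaction types are the auxiliary-controlled, lanthanide-triflate-promoted Mn(OAc)3 oxidative radical polyene cyclisation of β-keto esters and the Mn(OAc)3/copper-salt oxidative lactonisation of alkenes by radical-to-cation crossover.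

**Step 7**
Reactants: 14 (1R,2S,5R)-8-phenylmenthyl 3,13-dioxo-8α,13-epoxy-14,15,16-trinorlabdan-19-oate
Product: 16 (1R,2S,5R)-8-phenylmenthyl 13-oxo-8α,13-epoxy-14,15,16-trinorlabdan-19-oate, via C3 tosylhydrazone 15 (not isolated)
Conditions: TsNHNH2, EtOH, 78 °C; evaporate; catecholborane, CHCl3, 0 °C → rt; NaOAc·3H2O, 60 °C
Reagents that add atoms: none
Why: Caglioti-type deoxygenation, in which only the ketone forms a tosylhydrazone and hydride delivery from catecholborane followed by loss of sulfinate and N2 leaves CH2 at C3 without touching lactone, ester or any stereocentre.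

**Step 8**
Reactants: 16 (1R,2S,5R)-8-phenylmenthyl 13-oxo-8α,13-epoxy-14,15,16-trinorlabdan-19-oate
Product: 18 (1R,2S,5R)-8-phenylmenthyl 8α-hydroxy-13-oxo-16-norlabd-14-en-19-oate, via lithium hemiketalate 17 (not isolated)
Conditions: CH2=CHLi (from Sn(CH=CH2)4 + MeLi, Et2O, 0 °C), THF, −78 °C; aq NH4Cl, −78 °C
Reagents that add atoms: vinyllithium, [Li]C=C, generated from tetravinylstannane, C=C[Sn](C=C)(C=C)C=C
Why: 1,2-Addition of an organolithium to the lactone stops at the tetrahedral lithium hemiketalate at −78 °C (the leaving group would be a tertiary alkoxide), and work-up opens it to the vinyl ketone and frees the 8α-OH with the C8–O bond never broken; the neopentyl C19 ester is too hindered to react.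

**Step 9**
Reactants: 18 (1R,2S,5R)-8-phenylmenthyl 8α-hydroxy-13-oxo-16-norlabd-14-en-19-oate
Product: 19 (1R,2S,5R)-8-phenylmenthyl 8α-hydroxylabda-13(16),14-dien-19-oate
Conditions: Ph3PCH3Br, KOtBu, THF, 0 °C → rt
Reagents that add atoms: methylenetriphenylphosphorane, C=P(c1ccccc1)(c1ccccc1)c1ccccc1, generated from methyltriphenylphosphonium bromide, C[P+](c1ccccc1)(c1ccccc1)c1ccccc1.[Br-]
Why: Wittig methylenation of the ketone carbonyl gives the C13=C16 bond and hence the 2-substituted buta-1,3-diene directly.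

**Step 10**
Reactants: 19 (1R,2S,5R)-8-phenylmenthyl 8α-hydroxylabda-13(16),14-dien-19-oate
Product: 20 labda-13(16),14-diene-8α,19-diol
Conditions: LiAlH4, THF, 0 °C → reflux; aqueous work-up (8 recovered)
Reagents that add atoms: none
Why: Hydride reduction of the hindered axial ester gives the C19 primary alcohol and releases the auxiliary, while the unactivated diene and the tertiary alcohol are inert.

**Step 11**
Reactants: 20 labda-13(16),14-diene-8α,19-diol; 21 (E)-3-(4-methoxyphenyl)prop-2-enoyl chloride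
Product: 22 8α-hydroxylabda-13(16),14-dien-19-yl (E)-3-(4-methoxyphenyl)prop-2-enoate
Conditions: Et3N, DMAP (0.1 equiv), CH2Cl2, 0 °C → rt
Reagents that add atoms: none
Why: DMAP-catalysed acylation (nucleophilic catalysis) is selective for the primary C19–OH over the tertiary 8-OH, and the (E)-geometry is carried in with the acid chloride.

**Compound list**
1 | geranyl bromide, (2E)-1-bromo-3,7-dimethylocta-2,6-diene | CC(C)=CCC/C(C)=C/CBr | starting material
2 | tert-butyl acetate | CC(=O)OC(C)(C)C | starting material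
3 | lithium enolate of tert-butyl acetate | C=C([O-])OC(C)(C)C.[Li+] | intermediate
4 | tert-butyl (4E)-5,9-dimethyldeca-4,8-dienoate | CC(C)=CCC/C(C)=C/CCC(=O)OC(C)(C)C | intermediate
5 | tert-butyl (4E,8E)-10-hydroxy-5,9-dimethyldeca-4,8-dienoate | OC/C(C)=C/CC/C(C)=C/CCC(=O)OC(C)(C)C | intermediate
6 | tert-butyl (4E,8E)-10-bromo-5,9-dimethyldeca-4,8-dienoate | BrC/C(C)=C/CC/C(C)=C/CCC(=O)OC(C)(C)C | intermediate
7 | ethyl 2-methyl-3-oxobutanoate | CCOC(=O)C(C)C(C)=O | starting material
8 | (1R,2S,5R)-5-methyl-2-(2-phenylpropan-2-yl)cyclohexan-1-ol, (−)-8-phenylmenthol | O[C@@H]1C[C@H](C)CC[C@H]1C(C)(C)c1ccccc1 | starting material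
9 | (1R,2S,5R)-8-phenylmenthyl 2-methyl-3-oxobutanoate (both C2 epimers) | CC(=O)C(C)C(=O)O[C@@H]1C[C@H](C)CC[C@H]1C(C)(C)c1ccccc1 | intermediate
10 | sodium lithium dienolate (dianion) of 9 | C=C([O-])C(C)=C([O-])O[C@@H]1C[C@H](C)CC[C@H]1C(C)(C)c1ccccc1.[Na+].[Li+] | intermediate
11 | 1-[(1R,2S,5R)-8-phenylmenthyl] 14-tert-butyl (6E,10E)-2,6,10-trimethyl-3-oxotetradeca-6,10-dienedioate (both C2 epimers) | CC(C)(C)OC(=O)CC/C=C(C)/CC/C=C(C)/CCC(=O)C(C)C(=O)O[C@@H]1C[C@H](C)CC[C@H]1C(C)(C)c1ccccc1 | intermediate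
12 | C2 radical of 11 (the future C4; planar α-keto ester radical) | CC(C)(C)OC(=O)CC/C=C(C)/CC/C=C(C)/CCC(=O)[C](C)C(=O)O[C@@H]1C[C@H](C)CC[C@H]1C(C)(C)c1ccccc1 | intermediate
13 | bicyclic C8 cation: trans-decalin with 3-oxo, 4α-CH3, 4β-CO2R*, 5α-H, 9α-H, 10β-CH3 and the CH2CH2CO2tBu arm on C9β | CC(C)(C)OC(=O)CC[C@@H]1[C@@]2(C)CCC(=O)[C@](C)(C(=O)O[C@@H]3C[C@H](C)CC[C@H]3C(C)(C)c3ccccc3)[C@@H]2CC[C+]1C | intermediate
14 | (1R,2S,5R)-8-phenylmenthyl 3,13-dioxo-8α,13-epoxy-14,15,16-trinorlabdan-19-oate (4α-CH3, 4β-CO2R*, 5α-H, 8β-CH3, 9α-H, 10β-CH3; trans-fused δ-lactone) | O=C1CC[C@@H]2[C@@]3(C)CCC(=O)[C@](C)(C(=O)O[C@@H]4C[C@H](C)CC[C@H]4C(C)(C)c4ccccc4)[C@@H]3CC[C@@]2(C)O1 | intermediate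
15 | C3 tosylhydrazone of 14 | O=C1CC[C@@H]2[C@@]3(C)CCC(=NNS(=O)(=O)c4ccc(C)cc4)[C@](C)(C(=O)O[C@@H]4C[C@H](C)CC[C@H]4C(C)(C)c4ccccc4)[C@@H]3CC[C@@]2(C)O1 | intermediate
16 | (1R,2S,5R)-8-phenylmenthyl 13-oxo-8α,13-epoxy-14,15,16-trinorlabdan-19-oate | O=C1CC[C@@H]2[C@@]3(C)CCC[C@](C)(C(=O)O[C@@H]4C[C@H](C)CC[C@H]4C(C)(C)c4ccccc4)[C@@H]3CC[C@@]2(C)O1 | intermediate
17 | lithium 13-vinyl hemiketalate of 16 (C13 configuration undefined) | C=CC1([O-])CC[C@@H]2[C@@]3(C)CCC[C@](C)(C(=O)O[C@@H]4C[C@H](C)CC[C@H]4C(C)(C)c4ccccc4)[C@@H]3CC[C@@]2(C)O1.[Li+] | intermediate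
18 | (1R,2S,5R)-8-phenylmenthyl 8α-hydroxy-13-oxo-16-norlabd-14-en-19-oate | C=CC(=O)CC[C@@H]1[C@@]2(C)CCC[C@](C)(C(=O)O[C@@H]3C[C@H](C)CC[C@H]3C(C)(C)c3ccccc3)[C@@H]2CC[C@@]1(C)O | intermediate
19 | (1R,2S,5R)-8-phenylmenthyl 8α-hydroxylabda-13(16),14-dien-19-oate | C=CC(=C)CC[C@@H]1[C@@]2(C)CCC[C@](C)(C(=O)O[C@@H]3C[C@H](C)CC[C@H]3C(C)(C)c3ccccc3)[C@@H]2CC[C@@]1(C)O | intermediate
20 | labda-13(16),14-diene-8α,19-diol | C=CC(=C)CC[C@@H]1[C@@]2(C)CCC[C@](C)(CO)[C@@H]2CC[C@@]1(C)O | intermediate
21 | (E)-3-(4-methoxyphenyl)prop-2-enoyl chloride | COc1ccc(/C=C/C(=O)Cl)cc1 | starting material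
22 | (4S,5R,8R,9R,10S)-8α-hydroxylabda-13(16),14-dien-19-yl (E)-3-(4-methoxyphenyl)prop-2-enoate, CNP0249194.1 | C=CC(=C)CC[C@@H]1[C@@]2(C)CCC[C@](C)(COC(=O)/C=C/c3ccc(OC)cc3)[C@@H]2CC[C@@]1(C)O | target

**Count**
Total: 11 steps. Longest linear sequence: 10 steps (1, 2, 3, 5, 6, 7, 8, 9, 10, 11 from geranyl bromide); step 4 is a one-step side branch.

**Three steps most likely to fail**

Step 6 is the main risk. The lactone-forming termination is unprecedented in this cascade: the C8 radical may instead end as alkene mixtures, the cation may be captured on the β-face, and the facial control by the auxiliary with an alkene terminator is extrapolated from arene-terminated cases. If the sense of induction proved opposite, the antipodal auxiliary would correct it. Fallback: setting out from 11, the same Mn(OAc)3/Yb(OTf)3 cyclisation is run with Cu(OAc)2 (1 equiv), so that the C8 radical is taken through an organocopper species to the exocyclic alkene by β-hydride elimination, giving (1R,2S,5R)-8-phenylmenthyl 13-tert-butoxy-3,13-dioxo-14,15,16-trinorlabd-8(17)-en-19-oate F1. The lactone is then closed in a separate Brønsted-acid step (CF3CO2H, CH2Cl2, 0 °C): Markovnikov protonation of C8=C17, capture by the tert-butyl ester from the α-face and loss of isobutene, which comes back to the route at 14.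

Step 9 is the second risk. The vinyl ketone 18 is a good Michael acceptor and the ylide is basic, so conjugate addition or polymerisation can erode the methylenation, and step 8 can also over-add. Fallback: setting out from 16, MeLi (THF, −78 °C) gives the methyl ketone (1R,2S,5R)-8-phenylmenthyl 8α-hydroxy-13-oxo-14,15-dinorlabdan-19-oate F2. Kinetic deprotonation at the methyl group with LiN(iPr)2 (2.2 equiv) and trapping with PhNTf2 at −78 °C gives the terminal enol triflate (1R,2S,5R)-8-phenylmenthyl 8α-hydroxy-13-(trifluoromethylsulfonyloxy)-14,15-dinorlabd-13(16)-en-19-oate F3. Stille coupling with Bu3SnCH=CH2 (Pd(PPh3)4, LiCl, THF, 60 °C) comes back to the route at 19.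

Step 7 is the third risk. The C3 ketone sits next to the quaternary C4 carrying a bulky axial ester, so hydrazone formation may be slow and reduction of a hindered hydrazone can divert to alkene. Fallback: setting out from 14, ethane-1,2-dithiol and BF3·OEt2 (CH2Cl2, rt) give the dithiolane (1R,2S,5R)-8-phenylmenthyl 3,3-(ethane-1,2-diyldisulfanediyl)-13-oxo-8α,13-epoxy-14,15,16-trinorlabdan-19-oate F4. Desulfurisation with Raney Ni (EtOH, reflux; no C=C bond is present at this stage) comes back to the route at 16.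

**Further compounds**
F1 | step 6 | (1R,2S,5R)-8-phenylmenthyl 13-tert-butoxy-3,13-dioxo-14,15,16-trinorlabd-8(17)-en-19-oate | CC(C)(C)OC(=O)CC[C@@H]1[C@@]2(C)CCC(=O)[C@](C)(C(=O)O[C@@H]3C[C@H](C)CC[C@H]3C(C)(C)c3ccccc3)[C@@H]2CCC1=C
F2 | step 9 | (1R,2S,5R)-8-phenylmenthyl 8α-hydroxy-13-oxo-14,15-dinorlabdan-19-oate | CC(=O)CC[C@@H]1[C@@]2(C)CCC[C@](C)(C(=O)O[C@@H]3C[C@H](C)CC[C@H]3C(C)(C)c3ccccc3)[C@@H]2CC[C@@]1(C)O
F3 | step 9 | (1R,2S,5R)-8-phenylmenthyl 8α-hydroxy-13-(trifluoromethylsulfonyloxy)-14,15-dinorlabd-13(16)-en-19-oate | C=C(OS(=O)(=O)C(F)(F)F)CC[C@@H]1[C@@]2(C)CCC[C@](C)(C(=O)O[C@@H]3C[C@H](C)CC[C@H]3C(C)(C)c3ccccc3)[C@@H]2CC[C@@]1(C)O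
F4 | step 7 | (1R,2S,5R)-8-phenylmenthyl 3,3-(ethane-1,2-diyldisulfanediyl)-13-oxo-8α,13-epoxy-14,15,16-trinorlabdan-19-oate | O=C1CC[C@@H]2[C@@]3(C)CCC4(SCCS4)[C@](C)(C(=O)O[C@@H]5C[C@H](C)CC[C@H]5C(C)(C)c5ccccc5)[C@@H]3CC[C@@]2(C)O1
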